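The route rests on cutting the Z C1'=C2' alkene of the side chain (lactone numbered O1, C2, C3=C4, C5, C6; chain C1' to C10' counted from C6). The oxygens on ring carbon C6 and on C4' lie 1,5 to each other across this alkene, so a single diisopropylsilicon atom can join them. Ring-closing metathesis of the resulting bis-alkoxysilane 27, which carries a vinyl group on C6 and an allyl group on C4', forms C1'=C2' inside a 1,3-dioxa-2-silacyclooct-5-ene (28), a ring too small to hold a trans alkene. Tether and 6',8'-acetonide are later removed together while O6 closes the dihydropyranone ring.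

Key step: step 13

Remark: the target is 6S,4'R,6'S,8'R, so C4'/C6' is a syn-1,3-diol and C6'/C8' an anti-1,3-diol, and the acetonide is therefore trans-disubstituted. Where a CIP label of an intermediate differs from that of the target atom, only the priorities have changed, not the configuration.
Assumption: (−)-Ipc2BOMe [(−)-B-methoxydiisopinocampheylborane, from (+)-α-pinene], its enantiomer (+)-Ipc2BOMe, diisopropyl D-(−)-tartrate and phosphonate 31 are bought.

Step 1
Reactants: 1 3-phenylpropanal; 2 allylmagnesium bromide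
Product: 4 (3R)-1-phenylhex-5-en-3-ol, via borinate ester 3 (not isolated)
Conditions: (−)-Ipc2BOMe, allylMgBr, Et2O, 0 °C → rt; then 1, −78 °C; NaOH, H2O2, rt
Reagents that add atoms: allylmagnesium bromide, C=CC[Mg]Br
Why: Brown asymmetric allylboration: the allylborane formed in the flask from (−)-Ipc2BOMe and allylmagnesium bromide delivers allyl through a closed six-membered chair transition state to the Si face of the aldehyde, so C8' should be set as R under reagent control.

Step 2
Reactants: 4 (3R)-1-phenylhex-5-en-3-ol; 5 tert-butyl(chloro)dimethylsilane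
Product: 6 tert-butyldimethyl{[(3R)-1-phenylhex-5-en-3-yl]oxy}silane
Conditions: TBSCl, imidazole, DMF, rt
Reagents that add atoms: tert-butyl(chloro)dimethylsilane, CC(C)(C)[Si](C)(C)Cl
Why: Imidazole-promoted silylation of a secondary alcohol is routine and masks O8' so that the alkene can be cleaved and the next allylation run on an aldehyde free of a β-hydroxyl.

Step 3
Reactants: 6 tert-butyldimethyl{[(3R)-1-phenylhex-5-en-3-yl]oxy}silane
Product: 8 (3R)-3-[(tert-butyldimethylsilyl)oxy]-5-phenylpentanal, via ozonide 7 (not isolated)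
Conditions: O3, CH2Cl2, −78 °C; then PPh3, −78 °C → rt
Reagents that add atoms: ozone, [O-][O+]=O
Why: Ozonolysis, that is 1,3-dipolar cycloaddition of ozone to the terminal alkene and reduction of the ozonide by PPh3, should give the β-silyloxy aldehyde while the silyl ether and the C8' centre, which is not α to the carbonyl, stay untouched.

Step 4
Reactants: 8 (3R)-3-[(tert-butyldimethylsilyl)oxy]-5-phenylpentanal; 2 allylmagnesium bromide
Product: 10 (4R,6R)-6-[(tert-butyldimethylsilyl)oxy]-8-phenyloct-1-en-4-ol, via borinate ester 9 (not isolated)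
Conditions: (+)-Ipc2BOMe, allylMgBr, Et2O, 0 °C → rt; then 8, −78 °C; NaOH, H2O2, rt
Reagents that add atoms: allylmagnesium bromide, C=CC[Mg]Br
Why: Brown asymmetric allylboration using the enantiomeric reagent from (+)-Ipc2BOMe should add allyl to the Re face under reagent control and thereby set C6' anti to the C8' silyloxy group.

Step 5
Reactants: 10 (4R,6R)-6-[(tert-butyldimethylsilyl)oxy]-8-phenyloct-1-en-4-ol; 11 2,2-dimethoxypropane
Product: 13 (4R,6R)-2,2-dimethyl-4-(2-phenylethyl)-6-(prop-2-en-1-yl)-1,3-dioxane, via diol 12 (not isolated)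
Conditions: TsOH·H2O (cat.), MeOH, rt; evaporate; then 2,2-dimethoxypropane, acetone, rt; Et3N
Reagents that add atoms: 2,2-dimethoxypropane, COC(C)(C)OC
Why: Acid-catalysed methanolysis of the silyl ether followed in the same flask by transketalisation of the freed anti-1,3-diol gives the trans-4,6-disubstituted 1,3-dioxane without any bond to a stereocentre being broken.

Step 6
Reactants: 13 (4R,6R)-2,2-dimethyl-4-(2-phenylethyl)-6-(prop-2-en-1-yl)-1,3-dioxane
Product: 15 2-[(4S,6R)-2,2-dimethyl-6-(2-phenylethyl)-1,3-dioxan-4-yl]acetaldehyde, via ozonide 14 (not isolated)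
Conditions: O3, CH2Cl2, −78 °C; then PPh3, −78 °C → rt
Reagents that add atoms: ozone, [O-][O+]=O
Why: Ozonolysis followed by PPh3 reduction of the ozonide shortens the allyl group to the C4' aldehyde, and neither ozone nor PPh3 affects the acetonide or the two stereocentres.

Step 7
Reactants: 15 2-[(4S,6R)-2,2-dimethyl-6-(2-phenylethyl)-1,3-dioxan-4-yl]acetaldehyde; 2 allylmagnesium bromide
Product: 17 (2R)-1-[(4R,6R)-2,2-dimethyl-6-(2-phenylethyl)-1,3-dioxan-4-yl]pent-4-en-2-ol, via borinate ester 16 (not isolated)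
Conditions: (+)-Ipc2BOMe, allylMgBr, Et2O, 0 °C → rt; then 15, −78 °C; NaOH, H2O2, rt
Reagents that add atoms: allylmagnesium bromide, C=CC[Mg]Br
Why: A third Brown asymmetric allylboration, again using the reagent from (+)-Ipc2BOMe, should add allyl to the Re face under reagent control and set C4' as R, syn to O6', while installing the allyl terminus needed for metathesis.

Step 8
Reactants: 18 propane-1,3-diol; 19 4-methoxybenzyl chloride
Product: 20 3-[(4-methoxybenzyl)oxy]propan-1-ol
Conditions: NaH, THF/DMF, 0 °C; then 4-methoxybenzyl chloride, Bu4NI (cat.), rt (diol in threefold excess)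
Reagents that add atoms: 4-methoxybenzyl chloride, COc1ccc(CCl)cc1
Why: Williamson etherification of the sodium monoalkoxide gives the mono-ether selectively because the symmetrical diol is used in threefold excess.

Step 9
Reactants: 20 3-[(4-methoxybenzyl)oxy]propan-1-ol
Product: 21 3-[(4-methoxybenzyl)oxy]propanal
Conditions: TEMPO (2,2,6,6-tetramethylpiperidin-1-oxyl, cat.), PhI(OAc)2, CH2Cl2, rt
Reagents that add atoms: none
Why: Nitroxyl-catalysed oxidation by PhI(OAc)2 stops at the aldehyde and leaves the 4-methoxybenzyl ether intact.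

Step 10
Reactants: 21 3-[(4-methoxybenzyl)oxy]propanal; 22 vinylmagnesium bromide
Product: 23 rac-5-[(4-methoxybenzyl)oxy]pent-1-en-3-ol
Conditions: CH2=CHMgBr, THF, −78 → 0 °C
Reagents that add atoms: vinylmagnesium bromide, C=C[Mg]Br
Why: Grignard 1,2-addition of the vinyl nucleophile to the aldehyde creates the C6 carbinol as a racemate, which the next step resolves.

Step 11
Reactants: 23 rac-5-[(4-methoxybenzyl)oxy]pent-1-en-3-ol
Product: 24 (3S)-5-[(4-methoxybenzyl)oxy]pent-1-en-3-ol
Conditions: Ti(OiPr)4 (0.2 equiv), diisopropyl D-(−)-tartrate (0.3 equiv), t-BuOOH (0.6 equiv), 4 Å molecular sieves, CH2Cl2, −20 °C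
Reagents that add atoms: none
Why: Sharpless kinetic resolution: the titanium tartrate catalyst built from diisopropyl D-tartrate should epoxidise the R alcohol far faster than the S alcohol, so that stopping just past half conversion leaves the S alcohol, the future C6 centre, in high enantiomeric purity.

Step 12
Reactants: 24 (3S)-5-[(4-methoxybenzyl)oxy]pent-1-en-3-ol; 25 dichlorodi(propan-2-yl)silane; 17 (2R)-1-[(4R,6R)-2,2-dimethyl-6-(2-phenylethyl)-1,3-dioxan-4-yl]pent-4-en-2-ol
Product: 27 mixed diisopropylsilaketal joining O3 of 24 to O2 of 17, via chlorosilane 26 (not isolated)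
Conditions: 24, iPr2SiCl2, imidazole, CH2Cl2, 0 °C; then 17, 4-(dimethylamino)pyridine (cat.), rt → 40 °C
Reagents that add atoms: dichlorodi(propan-2-yl)silane, CC(C)[Si](Cl)(Cl)C(C)C
Why: Stepwise nucleophilic substitution at silicon works because the first chloride of iPr2SiCl2 is displaced quickly by the allylic alcohol whereas the second is slowed by the two isopropyl groups, so the monochloride persists until the homoallylic alcohol is added and no carbon stereocentre is touched.

Step 13
Reactants: 27 mixed diisopropylsilaketal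
Product: 28 (4S,5Z,8R)-8-{[(4S,6R)-2,2-dimethyl-6-(2-phenylethyl)-1,3-dioxan-4-yl]methyl}-4-{2-[(4-methoxybenzyl)oxy]ethyl}-2,2-di(propan-2-yl)-1,3-dioxa-2-silacyclooct-5-ene
Conditions: second-generation Grubbs catalyst RuCl2(=CHPh)(PCy3)(H2IMes) (10 mol %), CH2Cl2 (3 mM), reflux
Reagents that add atoms: none
Why: The ruthenium benzylidene first exchanges with the unhindered allyl terminus on C4', the new alkylidene then adds [2+2] to the C6 vinyl group, and cycloreversion of the ruthenacyclobutane expels ethene and forms C1'=C2'. This is a temporary silicon-tethered ring-closing olefin metathesis of a bis-alkoxysilane built from one allylic and one homoallylic alcohol, a known way to eight-membered cyclic silaketals. The single new ring, the 1,3-dioxa-2-silacyclooct-5-ene (Si, O, C6, C1', C2', C3', C4', O), closes by metathesis between the two terminal alkenes. No stereocentre is created and the four existing ones (C6, C4', C6', C8') are spectators. The selectivity needed is alkene geometry, and it is secured by ring size, since an E double bond in an eight-membered ring would be severely strained and only the Z ring should form whatever the catalyst. High dilution holds back intermolecular metathesis, the two isopropyl groups favour the folded conformer and shield the Si–O bonds, and the substrate has no third alkene because the enoate is introduced later.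

Step 14
Reactants: 28 eight-membered Z-silaketal
Product: 29 2-[(4S,5Z,8R)-8-{[(4S,6R)-2,2-dimethyl-6-(2-phenylethyl)-1,3-dioxan-4-yl]methyl}-2,2-di(propan-2-yl)-1,3-dioxa-2-silacyclooct-5-en-4-yl]ethan-1-ol
Conditions: DDQ, CH2Cl2/pH 7 phosphate buffer, 0 °C → rt
Reagents that add atoms: none
Why: Oxidative cleavage of the 4-methoxybenzyl ether by DDQ, through hydride abstraction from the electron-rich benzylic position and hydrolysis of the resulting oxocarbenium ion, frees the C4 alcohol while the hindered silaketal and the acetonide tolerate the buffered medium.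

Step 15
Reactants: 29 primary alcohol
Product: 30 2-[(4S,5Z,8R)-8-{[(4S,6R)-2,2-dimethyl-6-(2-phenylethyl)-1,3-dioxan-4-yl]methyl}-2,2-di(propan-2-yl)-1,3-dioxa-2-silacyclooct-5-en-4-yl]acetaldehyde
Conditions: Dess–Martin periodinane, NaHCO3, CH2Cl2, 0 °C → rt
Reagents that add atoms: none
Why: Dess–Martin oxidation buffered by NaHCO3 converts the primary alcohol into the C4 aldehyde under nearly neutral conditions, so the acetonide survives and C6, which lies β to the new carbonyl, cannot epimerise.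

Step 16
Reactants: 30 aldehyde; 31 methyl bis(2,2,2-trifluoroethyl)phosphonoacetate
Product: 32 methyl (2Z)-4-[(4S,5Z,8R)-8-{[(4S,6R)-2,2-dimethyl-6-(2-phenylethyl)-1,3-dioxan-4-yl]methyl}-2,2-di(propan-2-yl)-1,3-dioxa-2-silacyclooct-5-en-4-yl]but-2-enoate
Conditions: (CF3CH2O)2P(O)CH2CO2Me, KN(SiMe3)2, 18-crown-6, THF, −78 °C
Reagents that add atoms: methyl bis(2,2,2-trifluoroethyl)phosphonoacetate, COC(=O)CP(=O)(OCC(F)(F)F)OCC(F)(F)F
Why: Still–Gennari olefination, in which the potassium anion of the bis(trifluoroethyl) phosphonate adds irreversibly at low temperature and the electron-poor phosphorus speeds elimination from the first-formed adduct, should give the Z enoate (C3=C4) that is required for ring closure.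

Step 17
Reactants: 32 Z-enoate
Product: 34 (6S)-6-[(1Z,4R,6S,8R)-4,6,8-trihydroxy-10-phenyldec-1-en-1-yl]-5,6-dihydro-2H-pyran-2-one, via tetrol ester 33 (not isolated)
Conditions: 48% aq HF, MeCN, 0 °C → rt
Reagents that add atoms: none
Why: Aqueous HF cleaves both Si–O bonds and hydrolyses the strained trans-acetonide, and the freed O6 hydroxyl, held close to the ester by the Z C3=C4 bond, should close the six-membered lactone by acid-catalysed transesterification without any stereocentre being affected.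

Compound list
1 | 3-phenylpropanal | O=CCCc1ccccc1 | starting material
2 | allylmagnesium bromide | C=CC[Mg]Br | starting material
3 | (3R)-1-phenylhex-5-en-3-yl diisopinocampheylborinate (Ipc groups from (+)-α-pinene) | C[C@H]1[C@@H](C[C@@H]2C[C@H]1C2(C)C)B(O[C@@H](CC=C)CCc3ccccc3)[C@@H]4C[C@@H]5C[C@H]([C@H]4C)C5(C)C | intermediate
4 | (3R)-1-phenylhex-5-en-3-ol | C=CC[C@H](O)CCc1ccccc1 | intermediate
5 | tert-butyl(chloro)dimethylsilane | CC(C)(C)[Si](C)(C)Cl | starting material
6 | tert-butyldimethyl{[(3R)-1-phenylhex-5-en-3-yl]oxy}silane | C=CC[C@H](O[Si](C)(C)C(C)(C)C)CCc1ccccc1 | intermediate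
7 | tert-butyldimethyl{[(2R)-4-phenyl-1-(1,2,4-trioxolan-3-yl)butan-2-yl]oxy}silane (ozonide of 6, both epimers at the trioxolane carbon) | C1OC(C[C@H](O[Si](C)(C)C(C)(C)C)CCc2ccccc2)OO1 | intermediate
8 | (3R)-3-[(tert-butyldimethylsilyl)oxy]-5-phenylpentanal | O=CC[C@H](O[Si](C)(C)C(C)(C)C)CCc1ccccc1 | intermediate
9 | (4R,6R)-6-[(tert-butyldimethylsilyl)oxy]-8-phenyloct-1-en-4-yl diisopinocampheylborinate (Ipc groups from (−)-α-pinene) | C[C@@H]1[C@H](C[C@H]2C[C@@H]1C2(C)C)B(O[C@H](CC=C)C[C@H](O[Si](C)(C)C(C)(C)C)CCc3ccccc3)[C@H]4C[C@H]5C[C@@H]([C@@H]4C)C5(C)C | intermediate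
10 | (4R,6R)-6-[(tert-butyldimethylsilyl)oxy]-8-phenyloct-1-en-4-ol | C=CC[C@@H](O)C[C@H](O[Si](C)(C)C(C)(C)C)CCc1ccccc1 | intermediate
11 | 2,2-dimethoxypropane | COC(C)(C)OC | starting material
12 | (3R,5R)-1-phenyloct-7-ene-3,5-diol | C=CC[C@@H](O)C[C@H](O)CCc1ccccc1 | intermediate
13 | (4R,6R)-2,2-dimethyl-4-(2-phenylethyl)-6-(prop-2-en-1-yl)-1,3-dioxane (trans) | C=CC[C@@H]1C[C@@H](CCc2ccccc2)OC(C)(C)O1 | intermediate
14 | (4R,6S)-2,2-dimethyl-4-(2-phenylethyl)-6-[(1,2,4-trioxolan-3-yl)methyl]-1,3-dioxane (ozonide of 13, both epimers at the trioxolane carbon) | C1OC(C[C@@H]2C[C@@H](CCc3ccccc3)OC(C)(C)O2)OO1 | intermediate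
15 | 2-[(4S,6R)-2,2-dimethyl-6-(2-phenylethyl)-1,3-dioxan-4-yl]acetaldehyde | O=CC[C@@H]1C[C@@H](CCc2ccccc2)OC(C)(C)O1 | intermediate
16 | (2R)-1-[(4R,6R)-2,2-dimethyl-6-(2-phenylethyl)-1,3-dioxan-4-yl]pent-4-en-2-yl diisopinocampheylborinate (Ipc groups from (−)-α-pinene) | C[C@@H]1[C@H](C[C@H]2C[C@@H]1C2(C)C)B(O[C@H](CC=C)C[C@@H]3C[C@@H](CCc6ccccc6)OC(C)(C)O3)[C@H]4C[C@H]5C[C@@H]([C@@H]4C)C5(C)C | intermediate
17 | (2R)-1-[(4R,6R)-2,2-dimethyl-6-(2-phenylethyl)-1,3-dioxan-4-yl]pent-4-en-2-ol | C=CC[C@@H](O)C[C@@H]1C[C@@H](CCc2ccccc2)OC(C)(C)O1 | intermediate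
18 | propane-1,3-diol | OCCCO | starting material
19 | 4-methoxybenzyl chloride | COc1ccc(CCl)cc1 | starting material
20 | 3-[(4-methoxybenzyl)oxy]propan-1-ol | COc1ccc(COCCCO)cc1 | intermediate
21 | 3-[(4-methoxybenzyl)oxy]propanal | COc1ccc(COCCC=O)cc1 | intermediate
22 | vinylmagnesium bromide | C=C[Mg]Br | starting material
23 | rac-5-[(4-methoxybenzyl)oxy]pent-1-en-3-ol | COc1ccc(COCCC(O)C=C)cc1 | intermediate
24 | (3S)-5-[(4-methoxybenzyl)oxy]pent-1-en-3-ol | COc1ccc(COCC[C@@H](C=C)O)cc1 | intermediate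
25 | dichlorodi(propan-2-yl)silane | CC(C)[Si](Cl)(Cl)C(C)C | starting material
26 | chloro{[(3S)-5-[(4-methoxybenzyl)oxy]pent-1-en-3-yl]oxy}di(propan-2-yl)silane | COc1ccc(COCC[C@@H](C=C)O[Si](Cl)(C(C)C)C(C)C)cc1 | intermediate
27 | {[(2R)-1-[(4S,6R)-2,2-dimethyl-6-(2-phenylethyl)-1,3-dioxan-4-yl]pent-4-en-2-yl]oxy}{[(3S)-5-[(4-methoxybenzyl)oxy]pent-1-en-3-yl]oxy}di(propan-2-yl)silane (configurations as in 17 and 24) | COc1ccc(COCC[C@@H](C=C)O[Si](C(C)C)(C(C)C)O[C@H](CC=C)C[C@@H]2C[C@@H](CCc3ccccc3)OC(C)(C)O2)cc1 | intermediate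
28 | (4S,5Z,8R)-8-{[(4S,6R)-2,2-dimethyl-6-(2-phenylethyl)-1,3-dioxan-4-yl]methyl}-4-{2-[(4-methoxybenzyl)oxy]ethyl}-2,2-di(propan-2-yl)-1,3-dioxa-2-silacyclooct-5-ene | COc1ccc(COCC[C@H]2/C=C\C[C@H](C[C@@H]3C[C@@H](CCc4ccccc4)OC(C)(C)O3)O[Si](C(C)C)(C(C)C)O2)cc1 | intermediate
29 | 2-[(4S,5Z,8R)-8-{[(4S,6R)-2,2-dimethyl-6-(2-phenylethyl)-1,3-dioxan-4-yl]methyl}-2,2-di(propan-2-yl)-1,3-dioxa-2-silacyclooct-5-en-4-yl]ethan-1-ol | OCC[C@H]1/C=C\C[C@H](C[C@@H]2C[C@@H](CCc3ccccc3)OC(C)(C)O2)O[Si](C(C)C)(C(C)C)O1 | intermediate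
30 | 2-[(4S,5Z,8R)-8-{[(4S,6R)-2,2-dimethyl-6-(2-phenylethyl)-1,3-dioxan-4-yl]methyl}-2,2-di(propan-2-yl)-1,3-dioxa-2-silacyclooct-5-en-4-yl]acetaldehyde | O=CC[C@H]1/C=C\C[C@H](C[C@@H]2C[C@@H](CCc3ccccc3)OC(C)(C)O2)O[Si](C(C)C)(C(C)C)O1 | intermediate
31 | methyl bis(2,2,2-trifluoroethyl)phosphonoacetate | COC(=O)CP(=O)(OCC(F)(F)F)OCC(F)(F)F | starting material
32 | methyl (2Z)-4-[(4S,5Z,8R)-8-{[(4S,6R)-2,2-dimethyl-6-(2-phenylethyl)-1,3-dioxan-4-yl]methyl}-2,2-di(propan-2-yl)-1,3-dioxa-2-silacyclooct-5-en-4-yl]but-2-enoate | COC(=O)/C=C\C[C@H]1/C=C\C[C@H](C[C@@H]2C[C@@H](CCc3ccccc3)OC(C)(C)O2)O[Si](C(C)C)(C(C)C)O1 | intermediate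
33 | methyl (2Z,5S,6Z,9R,11S,13R)-5,9,11,13-tetrahydroxy-15-phenylpentadeca-2,6-dienoate | COC(=O)/C=C\C[C@H](O)/C=C\C[C@@H](O)C[C@@H](O)C[C@H](O)CCc1ccccc1 | intermediate
34 | (6S)-6-[(1Z,4R,6S,8R)-4,6,8-trihydroxy-10-phenyldec-1-en-1-yl]-5,6-dihydro-2H-pyran-2-one | O=C1C=CC[C@@H](/C=C\C[C@@H](O)C[C@@H](O)C[C@H](O)CCc2ccccc2)O1 | target

Total step count: 17.
Longest linear sequence: 13 steps (steps 1 to 7, then 12 to 17); the second branch (steps 8 to 11) joins at step 12.

Steps most likely to fail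

Step 13. What may go wrong: closure of the medium ring is outpaced by intermolecular metathesis at the allyl terminus, so that oligomers form while the catalyst decays. Fallback: make the Z alkene by semihydrogenation of an alkyne instead of by metathesis; it sets out from aldehydes 15 and 21 and comes back to the route at 28. Asymmetric propargylation of 15 (allenylboronic acid pinacol ester, catalytic 3,3'-bis(2,4,6-triisopropylphenyl)-1,1'-binaphthyl-2,2'-diyl hydrogen phosphate, enantiomer chosen for the R carbinol) should give the homopropargylic alcohol F1. Its zinc acetylide (Me2Zn, ProPhenol ligand, enantiomer chosen for the S carbinol, the free hydroxyl carried as its zinc alkoxide) adds to 21 to give the alkyne diol F2. Hydrogen over Pd on CaCO3 poisoned by Pb(OAc)2 and quinoline gives the Z-ene diol F3. iPr2Si(OTf)2 and 2,6-lutidine in dilute CH2Cl2 then bridge the two hydroxyls to give 28.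

Step 12. What may go wrong: the second substitution at the crowded silicon stalls, or both chlorides are displaced by 24 so that the symmetrical bis-ether forms. Fallback: pass through a hydrosilane and activate it in a separate operation; it sets out from 24 and comes back at 27. 24 and iPr2SiHCl (imidazole, CH2Cl2) give the hydrosilyl ether F4, which cannot be substituted twice. N-Bromosuccinimide (CH2Cl2, 0 °C) converts Si–H into Si–Br to give the bromosilane F5, used at once. Addition of 17, imidazole and 4-(dimethylamino)pyridine then gives 27.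

Step 16. What may go wrong: base-induced β-elimination of the allylic silyloxy group from the aldehyde, or leakage to the E enoate, which cannot lactonise. Fallback: reach the Z enoate by alkyne semihydrogenation; it sets out from 30 and comes back at 32. Corey–Fuchs olefination (CBr4, PPh3, 2,6-lutidine, CH2Cl2, 0 °C) gives the dibromoalkene F6. n-BuLi (2 equiv, THF, −78 °C) followed by methyl chloroformate gives the ynoate F7. Hydrogen over Pd on CaCO3 poisoned by Pb(OAc)2 and quinoline should reduce only the alkyne and give 32.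

Further compounds
F1 | step 13 | (2R)-1-[(4R,6R)-2,2-dimethyl-6-(2-phenylethyl)-1,3-dioxan-4-yl]pent-4-yn-2-ol | C#CC[C@@H](O)C[C@@H]1C[C@@H](CCc2ccccc2)OC(C)(C)O1
F2 | step 13 | (3S,7R)-8-[(4R,6R)-2,2-dimethyl-6-(2-phenylethyl)-1,3-dioxan-4-yl]-1-[(4-methoxybenzyl)oxy]oct-4-yne-3,7-diol | COc1ccc(COCC[C@H](O)C#CC[C@@H](O)C[C@@H]2C[C@@H](CCc3ccccc3)OC(C)(C)O2)cc1
F3 | step 13 | (3S,4Z,7R)-8-[(4R,6R)-2,2-dimethyl-6-(2-phenylethyl)-1,3-dioxan-4-yl]-1-[(4-methoxybenzyl)oxy]oct-4-ene-3,7-diol | COc1ccc(COCC[C@H](O)/C=C\C[C@@H](O)C[C@@H]2C[C@@H](CCc3ccccc3)OC(C)(C)O2)cc1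
F4 | step 12 | {[(3S)-5-[(4-methoxybenzyl)oxy]pent-1-en-3-yl]oxy}di(propan-2-yl)silane | COc1ccc(COCC[C@@H](C=C)O[SiH](C(C)C)C(C)C)cc1
F5 | step 12 | bromo{[(3S)-5-[(4-methoxybenzyl)oxy]pent-1-en-3-yl]oxy}di(propan-2-yl)silane | COc1ccc(COCC[C@@H](C=C)O[Si](Br)(C(C)C)C(C)C)cc1
F6 | step 16 | (4S,5Z,8R)-4-(3,3-dibromoprop-2-en-1-yl)-8-{[(4S,6R)-2,2-dimethyl-6-(2-phenylethyl)-1,3-dioxan-4-yl]methyl}-2,2-di(propan-2-yl)-1,3-dioxa-2-silacyclooct-5-ene | BrC(Br)=CC[C@H]1/C=C\C[C@H](C[C@@H]2C[C@@H](CCc3ccccc3)OC(C)(C)O2)O[Si](C(C)C)(C(C)C)O1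
F7 | step 16 | methyl 5-[(4S,5Z,8R)-8-{[(4S,6R)-2,2-dimethyl-6-(2-phenylethyl)-1,3-dioxan-4-yl]methyl}-2,2-di(propan-2-yl)-1,3-dioxa-2-silacyclooct-5-en-4-yl]pent-2-ynoate | COC(=O)C#CC[C@H]1/C=C\C[C@H](C[C@@H]2C[C@@H](CCc3ccccc3)OC(C)(C)O2)O[Si](C(C)C)(C(C)C)O1
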